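The numbers in the tables come from a simulation with constants of no real substance, noise included.

**Examiner:** Which species leads at the end of each flask, and how much first product does Friday's flask hold?

in all of them: starting material 0.0010 M
- delta: coupling partner 0.38 equiv; run made earlier
- gamma: coupling partner 2.1 equiv; run made earlier
- Sunday's: coupling partner 0.800 equiv; time 30 min
- Wednesday's: coupling partner 3.00 equiv; time 30 min
- Friday's: coupling partner 0.500 equiv; time 30 min

| run | time / min | first product / % | starting material / % |
|---|---|---|---|
| delta | 1.00 | 24 | 74 |
| delta | 3.00 | 23 | 69 |
| delta | 5.00 | 26 | 71 |
| delta | 8.00 | 27 | 72 |
| delta | 12.0 | 26 | 73 |
| delta | 15.0 | 26 | 71 |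
| gamma | 2.50 | 39 | 11 |
| gamma | 5.00 | 46 | 4 |
| gamma | 8.00 | 53 | 4 |
| gamma | 10.0 | 55 | 5 |
| gamma | 12.0 | 61 | 4 |
| gamma | 15.0 | 65 | 2 |

(standard deviation of a reading: 2 percentage points)

- which of these holds the largest part of the starting material at the end of Sunday's (first product / double product / starting material)
- which of these holds the largest part of the starting material at the end of Wednesday's (first product / double product / starting material)
- which of these holds the largest part of the starting material at the end of Friday's (first product / double product / starting material)
- amount of first product at the end of Friday's, in percent of the starting material charged



**Examiner:** What does the delta run show first?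

**Candidate:** Its starting material readings stay level from the one at 1.00 min to the last, near the scatter of 2 percentage points. So I read the lifetime of the coupling partner, its time constant, as about that first interval or shorter.

**Examiner:** How many lifetimes does a flask get?

**Candidate:** On that reading, Friday's gets about 30.0 if it keeps delta's clock, because its run is far longer than that interval. Its end is then a matter of counting, with the partner as limiting reagent.

**Examiner:** Counting what?

**Candidate:** By the mean of its readings, delta consumed 28.3% of its starting material with 0.38 equiv. The partner yield φ, starting material consumed per equivalent of partner charged, is therefore 0.746. Delta kept a fraction κ = 0.894 of the consumed material as first product.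

**Examiner:** Why should φ hold at another charge?

**Candidate:** It may not. It is read at one charge, 0.38 equiv. Friday's takes 0.500 equiv and Wednesday's 3.00 equiv.

**Examiner:** Your reckoning?

**Candidate:** Friday's: starting material 62.7%, first product 33.3%, so starting material leads. Sunday's: starting material 40.4%, first product 53.3%, so first product leads. On Wednesday's, φ times the charge is 2.24, more than the whole charge of starting material, so the count fails there. I follow the gamma run, whose first product readings were still rising at their last, 65%, and choose first product.

The forecast chooses first product for Sunday's, first product for Wednesday's and starting material for Friday's. It gives Friday's 35% first product, between 31% and 40%, above my figure. Its ground: “Some partner is therefore lost”.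

    starting material + coupling partner → first product (k = 68.0 L mol⁻¹ s⁻¹)
    coupling partner + first product ⇌ double product (K = 15000 L mol⁻¹, k = 41.0 L mol⁻¹ s⁻¹)
    coupling partner → decomposed reagent (k = 0.0170 s⁻¹)
    coupling partner + first product → over-reaction product (k = 11.0 L mol⁻¹ s⁻¹)

Friday's ends with starting material leading at 63.0% and first product at 35.6%, inside the forecast's range. Sunday's ends with first product leading at 52.0%, and Wednesday's with first product leading at 61.3%. A neighbour of Friday's takes 0.850 equiv of partner. There φ gives starting material 36.6% and first product 56.7%, so the lead should change. The neighbour ends with first product leading at 54.3% over starting material at 41.4%, and its own partner yield is 0.689.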